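Everything rests on the C6–C7 bond (carotenoid numbering) that joins the acyloxylated ring A to the polyene. The tetrasubstituted C5=C6 olefin of ring A, with C6 flanked by the quaternary C1, is the only possible enol of its parent ketone, so C6 is introduced as the enol triflate of esterified (4R,6R)-actinol, which also supplies C3. C7 is the single carbon separating C6 from commercial C30 β-apo-8′-carotenal (C8 to ring B) and serves as a linchpin: in one flask, lithiated bis(pinacolatoboryl)methane olefinates the aldehyde (E-C7=C8) and the resulting C31 alkenyl boronate is cross-coupled with the triflate under palladium catalysis, forming C6–C7 and completing the target from three components.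

Key step: step 3

Remark on the chemistry: (4R,6R)-actinol (1) is taken as a purchasable chiral-pool ketone; its methyl-bearing stereocentre is erased in step 2, so only its carbinol centre (the future C3) matters.

Step 1
Reactants: 1 (4R,6R)-4-hydroxy-2,2,6-trimethylcyclohexanone (actinol); 2 (9Z)-hexadec-9-enoic acid (palmitoleic acid)
Product: 3 (1R,5R)-3,3,5-trimethyl-4-oxocyclohexyl (9Z)-hexadec-9-enoate
Conditions: DCC, DMAP (cat.), CH2Cl2, 0 → 23 °C
Reagents that add atoms: none
Why: Steglich esterification, in which DMAP-catalysed acyl transfer from the O-acylisourea should acylate the secondary alcohol without touching its C–O stereocentre (retention), while the neutral conditions leave the Z olefin alone and any epimerisation α to the ketone is harmless because that carbon becomes sp2 in step 2.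

Step 2
Reactants: 3 (1R,5R)-3,3,5-trimethyl-4-oxocyclohexyl (9Z)-hexadec-9-enoate
Product: 4 (1R)-3,5,5-trimethyl-4-[(trifluoromethanesulfonyl)oxy]cyclohex-3-en-1-yl (9Z)-hexadec-9-enoate
Conditions: Tf2O, 2,6-di-tert-butyl-4-methylpyridine, CH2Cl2, 0 → 23 °C
Reagents that add atoms: trifluoromethanesulfonic anhydride, O=S(=O)(OS(=O)(=O)C(F)(F)F)C(F)(F)F
Why: Enol triflate formation under Stang conditions (O-triflylation of the ketone, then loss of the only α-hydrogen to the hindered pyridine) can give a single regioisomer because the other α-carbon is quaternary, the absence of a strong base spares the enolisable ester, and the carbinol stereocentre is not involved.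

Step 3
Reactants: 4 (1R)-3,5,5-trimethyl-4-[(trifluoromethanesulfonyl)oxy]cyclohex-3-en-1-yl (9Z)-hexadec-9-enoate; 5 bis(4,4,5,5-tetramethyl-1,3,2-dioxaborolan-2-yl)methane; 6 all-E-8′-apo-β-caroten-8′-al (β-apo-8′-carotenal)
Product: 9 (3R)-β,β-caroten-3-yl (9Z)-hexadec-9-enoate (all-E polyene; β-cryptoxanthin palmitoleate), via lithiated bis(pinacolatoboryl)methane 7 (not isolated), via C31 alkenyl pinacol boronate 8 (not isolated)
Conditions: 5, lithium 2,2,6,6-tetramethylpiperidide, THF, 0 °C; 6, −78 → 23 °C; then 4, Pd(OAc)2 (cat.), SPhos, degassed aq. K3PO4, THF/H2O, 45 °C, argon, dark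
Reagents that add atoms: none
Why: Lithium tetramethylpiperidide deprotonates 5 to the α,α-diboryl carbanion 7, which adds 1,2 to the C8 aldehyde of 6; the β-alkoxide closes onto boron and syn-eliminates lithium pinacolborate (boron–Wittig olefination) to give the E-alkenyl boronate 8, and zerovalent palladium formed from Pd(OAc)2 and SPhos then inserts into the C6–O bond of 4, the base-activated boronate transmetalates, and reductive elimination forms the C6–C7 bond (Suzuki–Miyaura coupling). The closest known reaction types are the boron–Wittig synthesis of trans-alkenyl boronates from aldehydes and geminal bis(boronates) and the Suzuki–Miyaura coupling of hindered 2,6,6-trimethylcyclohexenyl triflates with alkenylboron reagents, here run consecutively in one flask. No ring is closed. No stereocentre is created: the new C7=C8 double bond should be E because the polyenyl chain and the remaining boryl group lie trans in the four-membered elimination transition state, the coupling is stereoretentive at both sp2 carbons, and C3, the other E double bonds and the Z olefin of the acyl chain are not involved. The step needs 1,2- rather than conjugate addition to the polyenal, cross-coupling that outruns protodeboronation and ester cleavage, and reaction of palladium at C6 only; the non-enolisable aldehyde carbon C8 is the most electrophilic site of 6 toward the hard lithium carbanion at low temperature, the enol triflate is the sole oxidative-addition site of 4, and the bulky electron-rich biaryl phosphine and mild phosphate base compensate for the shielding of C6 by the C1 gem-dimethyl group and the C5 methyl group.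

Compound list
1 | (4R,6R)-4-hydroxy-2,2,6-trimethylcyclohexanone (actinol) | O[C@@H]1C[C@@H](C)C(=O)C(C)(C)C1 | starting material
2 | (9Z)-hexadec-9-enoic acid (palmitoleic acid) | CCCCCC/C=C\CCCCCCCC(=O)O | starting material
3 | (1R,5R)-3,3,5-trimethyl-4-oxocyclohexyl (9Z)-hexadec-9-enoate | CCCCCC/C=C\CCCCCCCC(=O)O[C@@H]1C[C@@H](C)C(=O)C(C)(C)C1 | intermediate
4 | (1R)-3,5,5-trimethyl-4-[(trifluoromethanesulfonyl)oxy]cyclohex-3-en-1-yl (9Z)-hexadec-9-enoate | CCCCCC/C=C\CCCCCCCC(=O)O[C@@H]1CC(C)=C(OS(=O)(=O)C(F)(F)F)C(C)(C)C1 | intermediate
5 | bis(4,4,5,5-tetramethyl-1,3,2-dioxaborolan-2-yl)methane | CC1(C)OB(CB2OC(C)(C)C(C)(C)O2)OC1(C)C | starting material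
6 | all-E-8′-apo-β-caroten-8′-al (β-apo-8′-carotenal) | O=C/C(C)=C/C=C/C(C)=C/C=C/C=C(C)/C=C/C=C(C)/C=C/C1=C(C)CCCC1(C)C | starting material
7 | lithio-bis(4,4,5,5-tetramethyl-1,3,2-dioxaborolan-2-yl)methane | [Li]C(B1OC(C)(C)C(C)(C)O1)B1OC(C)(C)C(C)(C)O1 | intermediate
8 | 2-[(1E,3E,5E,7E,9E,11E,13E,15E,17E)-3,7,12,16-tetramethyl-18-(2,6,6-trimethylcyclohex-1-en-1-yl)octadeca-1,3,5,7,9,11,13,15,17-nonaen-1-yl]-4,4,5,5-tetramethyl-1,3,2-dioxaborolane | CC1(C)OB(/C=C/C(C)=C/C=C/C(C)=C/C=C/C=C(C)/C=C/C=C(C)/C=C/C2=C(C)CCCC2(C)C)OC1(C)C | intermediate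
9 | (3R)-β,β-caroten-3-yl (9Z)-hexadec-9-enoate (all-E polyene) | CCCCCC/C=C\CCCCCCCC(=O)O[C@@H]1CC(C)=C(/C=C/C(C)=C/C=C/C(C)=C/C=C/C=C(C)/C=C/C=C(C)/C=C/C2=C(C)CCCC2(C)C)C(C)(C)C1 | target

Total step count: 3
Longest linear sequence: 3 steps (1 → 3 → 4 → 9); compounds 5 and 6 enter in the last step.

Steps most likely to fail

Step 3 (key step). Transmetalation at the hindered palladium–C6 centre may be slower than protodeboronation and geometric isomerisation of the polyenyl boronate, or the carbanion may add in a conjugate sense or eliminate with poor E selectivity. The fallback is a base-free Stille coupling with an isolated organotin partner. It sets out from 6: (dibromomethyl)tributylstannane F1, made from CH2Br2, lithium diisopropylamide and Bu3SnCl in THF at −100 °C, is combined with 6, CrCl2 (divalent chromium) and LiI in THF/DMF at 23 °C. This Hodgson–Takai stannyl olefination through a geminal dichromium species should give the all-E C31 alkenyl tributylstannane F2. F2 and triflate 4 are then coupled with Pd2(dba)3, AsPh3 and LiCl in N-methylpyrrolidone at 50 °C, a coupling type established for hindered trimethylcyclohexenyl triflates and polyenyl stannanes, and the route is rejoined at 9.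

Step 2. O-Triflylation and proton loss at the doubly hindered ketone may be sluggish, allowing acid-promoted methyl migration from the quaternary carbon or degradation of the ester to compete. The fallback separates triflation from the ester and uses a kinetic lithium enolate. It sets out from 1: TBSCl and imidazole in DMF give (4R,6R)-4-[(tert-butyldimethylsilyl)oxy]-2,2,6-trimethylcyclohexanone F3. Lithium diisopropylamide in THF at −78 °C followed by PhNTf2 gives (4R)-4-[(tert-butyldimethylsilyl)oxy]-2,6,6-trimethylcyclohex-1-en-1-yl trifluoromethanesulfonate F4. HF·pyridine in THF removes the silyl group to give (4R)-4-hydroxy-2,6,6-trimethylcyclohex-1-en-1-yl trifluoromethanesulfonate F5. Steglich esterification of F5 with 2 (DCC, DMAP, CH2Cl2) rejoins the route at 4.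

Step 1. Acyl transfer to the ring alcohol may be slower than O→N acyl migration in the O-acylisourea, diverting the acid to an unreactive N-acylurea. The fallback uses a preformed acyl chloride. It sets out from 2: oxalyl chloride with catalytic DMF in CH2Cl2 gives (9Z)-hexadec-9-enoyl chloride F6, which acylates 1 with pyridine and catalytic DMAP in CH2Cl2 at 0 °C, rejoining the route at 3.

Further compounds
F1 | step 3 | (dibromomethyl)tributylstannane | CCCC[Sn](CCCC)(CCCC)C(Br)Br
F2 | step 3 | tributyl[(1E,3E,5E,7E,9E,11E,13E,15E,17E)-3,7,12,16-tetramethyl-18-(2,6,6-trimethylcyclohex-1-en-1-yl)octadeca-1,3,5,7,9,11,13,15,17-nonaen-1-yl]stannane | CCCC[Sn](CCCC)(CCCC)/C=C/C(C)=C/C=C/C(C)=C/C=C/C=C(C)/C=C/C=C(C)/C=C/C1=C(C)CCCC1(C)C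
F3 | step 2 | (4R,6R)-4-[(tert-butyldimethylsilyl)oxy]-2,2,6-trimethylcyclohexanone | CC(C)(C)[Si](C)(C)O[C@@H]1C[C@@H](C)C(=O)C(C)(C)C1
F4 | step 2 | (4R)-4-[(tert-butyldimethylsilyl)oxy]-2,6,6-trimethylcyclohex-1-en-1-yl trifluoromethanesulfonate | CC(C)(C)[Si](C)(C)O[C@@H]1CC(C)=C(OS(=O)(=O)C(F)(F)F)C(C)(C)C1
F5 | step 2 | (4R)-4-hydroxy-2,6,6-trimethylcyclohex-1-en-1-yl trifluoromethanesulfonate | O[C@@H]1CC(C)=C(OS(=O)(=O)C(F)(F)F)C(C)(C)C1
F6 | step 1 | (9Z)-hexadec-9-enoyl chloride | CCCCCC/C=C\CCCCCCCC(=O)Cl
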